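## Numbering of compounds (used throughout)

"Prenyl" means 3-methylbut-2-en-1-yl. Ring A is numbered from the benzoyl-bearing carbon (C1).

1 2,4,6-trihydroxybenzophenone  
2 chloromethyl methyl ether  
3 2,6-dihydroxy-4-(methoxymethoxy)benzophenone  
4 3-chloro-3-methylbut-1-yne  
5 2-hydroxy-4-(methoxymethoxy)-6-(2-methylbut-3-yn-2-yloxy)benzophenone (mono-propargyl ether)  
6 4-(methoxymethoxy)-2,6-bis(2-methylbut-3-yn-2-yloxy)benzophenone  
7 4-(methoxymethoxy)-2-(2-methylbut-3-en-2-yloxy)-6-(2-methylbut-3-yn-2-yloxy)benzophenone (ene-yne ether)  
8 4-(methoxymethoxy)-2,6-bis(2-methylbut-3-en-2-yloxy)benzophenone  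
9 first ortho-dienone  
10 2-hydroxy-4-(methoxymethoxy)-6-(2-methylbut-3-en-2-yloxy)-3-prenylbenzophenone  
11 second ortho-dienone  
12 2,6-dihydroxy-4-(methoxymethoxy)-3,5-diprenylbenzophenone  
13 iodomethane  
14 2-hydroxy-6-methoxy-4-(methoxymethoxy)-3,5-diprenylbenzophenone  
15 2,4-dihydroxy-6-methoxy-3,5-diprenylbenzophenone (target)

## Analysis of the target

Compound 15 is a benzophenone in which ring B is an unsubstituted phenyl and ring A is a fully substituted phloroglucinol ring: C1 benzoyl, C2 OMe, C3 prenyl, C4 OH, C5 prenyl, C6 OH. There is no stereocentre and no alkene geometry to set, because each prenyl double bond ends in two methyl groups. The sensitive groups are the two prenyl chains, each ortho to a phenol, which cyclise to 2,2-dimethylchromans or add HX under acid. The electron-rich ring is also easily oxidised and easily alkylated on carbon. The difficulty is one of position only: six substituents must be placed correctly, and the three oxygens must be told apart. Only one ortho oxygen carries methyl, and the para oxygen, the most acidic and most accessible, carries none. The two prenyl groups must go onto carbon without O-prenylation or geminal dialkylation. The feature used is that C3 and C5 each lie ortho to an oxygen (O2 and O6) whose other ortho neighbour is C1, already occupied by the benzoyl group. A sigmatropic transfer from O2 can therefore end only at C3, and one from O6 only at C5. Without the methyl group, ring A has a mirror plane through C1 and C4, so symmetric intermediates can be used until the methylation.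

## Retrosynthetic reasoning

**15 to 14 (O4–CH2 bond of the acetal).** The last operation makes no skeletal bond; it only uncovers O4. The para hydroxyl would be alkylated before either ortho oxygen, so it must stay masked from the first step until the methyl group is in place. An acetal-type ether is chosen because it is indifferent to amine and carbonate bases, to semihydrogenation and to heat. The price is that the forward step must cleave it with acid mild enough to spare two prenyl groups standing next to phenols.

**14 to 12 and 13 (O–CH3 bond).** Removing the methyl group gives the symmetric diol 12. Methylation of either hydroxyl gives the same product, so the only selectivity required is single against double methylation. The remaining hydroxyl of 14 is locked to the carbonyl by a hydrogen bond and flanked by a prenyl group, which should secure this.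

**12 to 8 (C3–CH2 and C5–CH2 bonds, the key disconnection).** Both aryl–prenyl bonds are cut and each C5 unit is returned to the neighbouring oxygen as a tertiary allyl ether. The forward reaction passes through 9, 10 and 11. Other cuts are less attractive:
- cutting C1–C(=O) would require acylating a prenylated phenol under Lewis acid at the end;
- cutting ring bonds would mean building a hexasubstituted arene from open-chain parts;
- alkylating 3 directly on carbon leaves O- against C-attack and single against multiple alkylation uncontrolled.

The sigmatropic route makes the C–C bond formation intramolecular. The site is fixed by the blocked C1, and the linear prenyl group follows from inversion of the allyl unit.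

**8 to 6 (alkene from alkyne).** A tertiary allyl aryl ether cannot be made reliably by substitution at the tertiary carbon, since elimination and attack at the primary terminus intervene. The propargylic analogue 6 can be made, and semi-reduction of its two terminal alkynes (through 7) gives 8 with no geometry to control.

**6 to 3 and 4 (two O–C bonds).** Both ortho hydroxyls of 3 are etherified at the tertiary carbon of 4 by copper-catalysed propargylic substitution, through mono-ether 5. The symmetry of 3 means no site question arises; the step must only be driven to the second, hydrogen-bonded hydroxyl.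

**3 to 1 and 2 (O4–CH2 bond).** The acetal is placed on the para hydroxyl of 1, the one that is most acidic and is not held by the carbonyl. This leaves the ring, the benzoyl group and all three oxygens as they come in the starting material.

## Alternatives that were turned down

**Alternative 1: Danheiser benzannulation.**
- Disconnection: ring A is divided into a four-carbon and a two-carbon piece. 3-Methoxy-4-prenylcyclobut-2-en-1-one A2 supplies C4 (its carbonyl carbon), C3, C2 and C1. The siloxyalkyne triisopropyl[(5-methylhex-4-en-1-yn-1-yl)oxy]silane A3 supplies C5 and C6.
- Forward key step: heating opens A2 to a vinylketene, which adds (2+2) to A3, forming C4–C5 and C1–C6. The new four-membered ring opens in a four-electron process, and six-electron closure re-forms C3–C4. Tautomerisation gives 3-methoxy-2,6-diprenyl-5-(triisopropylsiloxy)phenol A1.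
- For it: it is convergent, and the position of every substituent follows from the connectivity of the partners. The three oxygens emerge already differentiated (OMe, free OH, silyl ether), so neither a protection of O4 nor a selective methylation is needed. On this point it is stronger than the chosen route.
- Against it: A1 carries hydrogen at C1, so the benzoyl group must still be introduced between an OMe and a silyloxy group on a pentasubstituted ring. Lewis-acid acylation there endangers the prenyl groups beside the free hydroxyl and the silyl ether. A halogenation–metalation detour would need extra protection steps. A2 and A3 each need several steps, and A3 is a skipped enyne ynol ether of limited stability.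
- Comparison: the chosen route starts with the ring and the benzoyl group in place and needs six linear steps. It accepts one protection and one monomethylation in exchange for that.

**Alternative 2: biomimetic Claisen cyclisation of a tetraketide.**
- Disconnection: ring A is opened between C1 and C6, leading to the open-chain methyl 3,5,7-trioxo-7-phenyl-2,4-diprenylheptanoate A5.
- Forward key step: with an alkoxide base in an alcohol, the methylene between the two ketones next to the phenyl ketone attacks the ester carbonyl. The six-membered ring closes and enolises to 2,4,6-trihydroxy-3,5-diprenylbenzophenone A4.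
- For it: it follows the biosynthetic logic. Ring, benzoyl group and both prenyl groups are set in one operation, and there is no question of where the prenyl groups sit. A4 is symmetric, as 12 is, and the ring construction needs no protecting group. On these points it is as strong as or stronger than the chosen route.
- Against it: A5 is a polycarbonyl chain substituted at two of its three active positions. It would have to be built by polyanion chemistry, and it can close through oxygen to pyranones as well as through carbon. A4 has three free hydroxyls, of which the para one is the most reactive. The target needs methyl on an ortho oxygen, so the same protect–methylate–deprotect endgame would follow, now starting with protection of a para hydroxyl flanked by two prenyl groups.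
- Comparison: the chosen route buys the ring, forms only two C–C bonds, and reaches the same kind of symmetric diol (12) with O4 already masked.

**Alternative 3: three-plus-three annulation.**
- Disconnection: the ring bonds C2–C3 and C5–C6 are cut. The symmetric ketone 2,10-dimethylundeca-2,9-dien-6-one A7 supplies C3, C4 and C5 with both prenyl groups. The ketene acetal dimethyl 2-(dimethoxymethylene)propanedioate A8 supplies C2, C1 and C6.
- Forward key step: the enolate of A7 displaces one methoxide from the acetal carbon of A8 (C2–C3). With excess base the second alpha carbon acylates the cis ester (C5–C6). The ring closes to methyl 2,4-dihydroxy-6-methoxy-3,5-diprenylbenzoate A6.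
- For it: the C2 methoxy group comes from the acetal, so the correct oxygen is methylated from the start. The prenyl groups arrive on carbon with the ketone. On oxygen differentiation and on avoiding C-prenylation it is clearly stronger than the chosen route.
- Against it: A6 carries an ester at C1 where the target has a benzoyl group. This ester is flanked by two oxygen substituents, deactivated by them and hydrogen-bonded. Converting it to a phenyl ketone would need phenol protection and an oxidation-state detour, or a hindered and possibly twofold addition of a phenyl organometallic. The annulation must also form two bonds at secondary alpha carbons, with O-acylation to a pyranone as a competing closure.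
- Comparison: the chosen route offers the benzoyl group at C1 from the first step and a shorter sequence.

Key step: step 4

Assumption: compounds 1, 2, 4 and 13 are taken as purchasable. The target has no stereocentre; the dienones 9 and 11 are racemic and transient.

## Route

Step 1  
Reactants: 1 2,4,6-trihydroxybenzophenone; 2 chloromethyl methyl ether  
Product: 3 2,6-dihydroxy-4-(methoxymethoxy)benzophenone  
Conditions: MOMCl (1.05 equiv), iPr2NEt (1.2 equiv), THF/CH2Cl2, 0 °C  
Reagents that add atoms: chloromethyl methyl ether, COCCl  
Why: Williamson-type O-alkylation with an alpha-chloro ether; the 4-OH, para to the ketone, is the most acidic and least hindered hydroxyl and is not held in a hydrogen bond to the carbonyl, so with one equivalent of electrophile and a weak amine base it should react first, and unreacted 1 or over-alkylated material can be separated and returned to 1.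

Step 2  
Reactants: 3 2,6-dihydroxy-4-(methoxymethoxy)benzophenone; 4 3-chloro-3-methylbut-1-yne  
Product: 6 4-(methoxymethoxy)-2,6-bis(2-methylbut-3-yn-2-yloxy)benzophenone, via mono-propargyl ether 5 (not isolated)  
Conditions: 4 (4 equiv), CuCl2·2H2O (1 mol%), DBU (4 equiv), MeCN, 0 °C to rt  
Reagents that add atoms: 3-chloro-3-methylbut-1-yne, C#CC(C)(C)Cl  
Why: Copper-catalysed propargylic etherification, in which the copper acetylide of 4 ionises to an electrophilic copper allenylidene that the phenoxide captures at the tertiary carbon, a reaction type established for phenols including ortho-acyl phenols; DBU is strong enough to deprotonate the hydrogen-bonded hydroxyl of 5, and the acetal at O4 is inert to base.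

Step 3  
Reactants: 6 4-(methoxymethoxy)-2,6-bis(2-methylbut-3-yn-2-yloxy)benzophenone  
Product: 8 4-(methoxymethoxy)-2,6-bis(2-methylbut-3-en-2-yloxy)benzophenone, via ene-yne ether 7 (not isolated)  
Conditions: H2 (1 atm), Pd/CaCO3 poisoned with Pb(OAc)2, quinoline, EtOAc, rt  
Reagents that add atoms: none  
Why: Lindlar-type semihydrogenation of terminal alkynes to terminal alkenes, where no alkene geometry arises; quinoline and stopping after two equivalents of H2 should prevent over-reduction, and the ketone, the acetal and the aryl ethers are untouched at room temperature.

Step 4  
Reactants: 8 4-(methoxymethoxy)-2,6-bis(2-methylbut-3-en-2-yloxy)benzophenone  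
Product: 12 2,6-dihydroxy-4-(methoxymethoxy)-3,5-diprenylbenzophenone, via first ortho-dienone 9 (not isolated), via mono-prenyl phenol 10 (not isolated), via second ortho-dienone 11 (not isolated)  
Conditions: degassed o-xylene, 130 °C, Ar, base-washed glassware  
Reagents that add atoms: none  
Why: On heating, each aryl 1,1-dimethylallyl ether should undergo a concerted (3,3) sigmatropic shift through a chair-like six-membered transition state in which the terminal CH2 of the allyl unit bonds to the hydrogen-bearing ortho carbon as the O–C(tertiary) bond breaks; the first shift gives dienone 9, which enolises to phenol 10, and the second gives dienone 11, which enolises to 12. The closest known reaction type is the aromatic Claisen rearrangement of aryl 1,1-dimethylallyl ethers to ortho-prenylphenols, applied here twice on one ring. No ring is closed and no stereocentre remains, since the sp3 ring carbon of 9 and 11 is lost on tautomerisation. The step needs ortho (C3, C5) rather than ipso (C1) transfer, and linear rather than branched attachment. The first is secured because each ether oxygen has only one ortho carbon bearing hydrogen, so only that path ends in irreversible aromatisation; the second follows from the suprafacial shift, which inverts the allyl unit. Transfer to C1 gives a dienone that cannot aromatise and should return to the ether, or less readily pass the unit on to the para carbon. Relief of crowding around the tertiary ethers beside the benzoyl group, and the new hydrogen bond to the ketone, should let the reaction run near 130 °C. Neutral, acid-free conditions are kept so that ionisation of the tertiary ethers with loss of isoprene does not compete.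

Step 5  
Reactants: 12 2,6-dihydroxy-4-(methoxymethoxy)-3,5-diprenylbenzophenone; 13 iodomethane  
Product: 14 2-hydroxy-6-methoxy-4-(methoxymethoxy)-3,5-diprenylbenzophenone  
Conditions: MeI (1.1 equiv), K2CO3 (1.2 equiv), acetone, rt  
Reagents that add atoms: iodomethane, CI  
Why: Williamson O-methylation; the two hydroxyls of 12 are equivalent and only one at a time can hydrogen-bond to the carbonyl, so one is alkylated readily, whereas in 14 the remaining hydroxyl is firmly chelated and flanked by a prenyl group, which should make a second methylation much slower; the acetal keeps the most reactive oxygen, O4, masked.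

Step 6  
Reactants: 14 2-hydroxy-6-methoxy-4-(methoxymethoxy)-3,5-diprenylbenzophenone  
Product: 15 2,4-dihydroxy-6-methoxy-3,5-diprenylbenzophenone  
Conditions: HCl (1 M) in MeOH, rt to 40 °C, stopped at full conversion  
Reagents that add atoms: none  
Why: Acid-catalysed acetal solvolysis through an oxocarbenium ion, with transfer of the CH2 unit to methanol; at this acidity and temperature protonation of the trisubstituted alkenes should be much slower than acetal cleavage, a selectivity commonly relied on for methoxymethyl ethers of prenylated phenols.

## Compound list

1 | 2,4,6-trihydroxybenzophenone | O=C(c1ccccc1)c1c(O)cc(O)cc1O | starting material  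
2 | chloromethyl methyl ether | COCCl | starting material  
3 | 2,6-dihydroxy-4-(methoxymethoxy)benzophenone | COCOc1cc(O)c(C(=O)c2ccccc2)c(O)c1 | intermediate  
4 | 3-chloro-3-methylbut-1-yne | C#CC(C)(C)Cl | starting material  
5 | 2-hydroxy-4-(methoxymethoxy)-6-(2-methylbut-3-yn-2-yloxy)benzophenone | C#CC(C)(C)Oc1cc(OCOC)cc(O)c1C(=O)c1ccccc1 | intermediate  
6 | 4-(methoxymethoxy)-2,6-bis(2-methylbut-3-yn-2-yloxy)benzophenone | C#CC(C)(C)Oc1cc(OCOC)cc(OC(C)(C)C#C)c1C(=O)c1ccccc1 | intermediate  
7 | 4-(methoxymethoxy)-2-(2-methylbut-3-en-2-yloxy)-6-(2-methylbut-3-yn-2-yloxy)benzophenone | C=CC(C)(C)Oc1cc(OCOC)cc(OC(C)(C)C#C)c1C(=O)c1ccccc1 | intermediate  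
8 | 4-(methoxymethoxy)-2,6-bis(2-methylbut-3-en-2-yloxy)benzophenone | C=CC(C)(C)Oc1cc(OCOC)cc(OC(C)(C)C=C)c1C(=O)c1ccccc1 | intermediate  
9 | 2-benzoyl-5-(methoxymethoxy)-3-(2-methylbut-3-en-2-yloxy)-6-prenylcyclohexa-2,4-dien-1-one (racemic, transient) | O=C1C(CC=C(C)C)C(OCOC)=CC(OC(C)(C)C=C)=C1C(=O)c1ccccc1 | intermediate  
10 | 2-hydroxy-4-(methoxymethoxy)-6-(2-methylbut-3-en-2-yloxy)-3-prenylbenzophenone | C=CC(C)(C)Oc1cc(OCOC)c(CC=C(C)C)c(O)c1C(=O)c1ccccc1 | intermediate  
11 | 2-benzoyl-3-hydroxy-5-(methoxymethoxy)-4,6-diprenylcyclohexa-2,4-dien-1-one (racemic, transient) | O=C1C(CC=C(C)C)C(OCOC)=C(CC=C(C)C)C(O)=C1C(=O)c1ccccc1 | intermediate  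
12 | 2,6-dihydroxy-4-(methoxymethoxy)-3,5-diprenylbenzophenone | COCOc1c(CC=C(C)C)c(O)c(C(=O)c2ccccc2)c(O)c1CC=C(C)C | intermediate  
13 | iodomethane | CI | starting material  
14 | 2-hydroxy-6-methoxy-4-(methoxymethoxy)-3,5-diprenylbenzophenone | COCOc1c(CC=C(C)C)c(O)c(C(=O)c2ccccc2)c(OC)c1CC=C(C)C | intermediate  
15 | 2,4-dihydroxy-6-methoxy-3,5-diprenylbenzophenone | COc1c(CC=C(C)C)c(O)c(CC=C(C)C)c(O)c1C(=O)c1ccccc1 | target

## Step count and least certain steps

Total step count: 6. Longest linear sequence: 6 steps (from 1; the route is fully linear).

**Step 4 (key step).**
- What may go wrong: the tertiary C–O bonds may ionise, because the departing phenoxide is stabilised by the ortho benzoyl group, and the allyl unit is then lost as a diene. The allyl unit may also be relayed through C1 to the para carbon, which would attach it through its tertiary carbon. The reaction may stall after the first shift.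
- Fallback (sets out from 3, returns at 12): the sigmatropic route is replaced by direct twofold C-alkylation of the ring carbons C3 and C5 of 3 with 1-bromo-3-methylbut-2-ene and DBU in THF at 0 °C to rt. This is the known base-mediated C-prenylation of acylphloroglucinols. It gives 12 in one step and bypasses 4 to 11, at the cost of competing O-alkylation and geminal dialkylation.

**Step 2.**
- What may go wrong: etherification may be incomplete. After the first ether is in place, the second hydroxyl is hydrogen-bonded to the carbonyl and faces a tertiary electrophile beside a crowded benzoyl group, so the reaction may stop at the mono-ether.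
- Fallback (sets out from 3, returns at 10): the ethers are placed one at a time.
  - With one equivalent of 4 under the same copper catalysis the reaction is stopped at 5, which is isolated.
  - Semihydrogenation gives 2-hydroxy-4-(methoxymethoxy)-6-(2-methylbut-3-en-2-yloxy)benzophenone F1.
  - Heating gives 2,6-dihydroxy-4-(methoxymethoxy)-3-prenylbenzophenone F2, in which one hydroxyl is again free of the carbonyl.
  - Etherification with 4 at the hydroxyl next to C5–H, the less hindered of the two, gives 2-hydroxy-4-(methoxymethoxy)-6-(2-methylbut-3-yn-2-yloxy)-3-prenylbenzophenone F3.
  - Semihydrogenation of F3 gives 10, and the second half of step 4 takes 10 to 12.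

**Step 1.**
- What may go wrong: poor selectivity in site and degree of alkylation. The electrophile is small and very reactive, so alkylation at an ortho hydroxyl or double alkylation may compete.
- Fallback (sets out from 1, returns at 15): the para oxygen is masked with a bulky silyl group, which should discriminate more strongly between the open 4-OH and the hydroxyls beside the benzoyl group.
  - Chlorotriisopropylsilane and imidazole in DMF give 2,6-dihydroxy-4-(triisopropylsilyloxy)benzophenone F4.
  - The conditions of step 2 give 2,6-bis(2-methylbut-3-yn-2-yloxy)-4-(triisopropylsilyloxy)benzophenone F5.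
  - Semihydrogenation gives 2,6-bis(2-methylbut-3-en-2-yloxy)-4-(triisopropylsilyloxy)benzophenone F6.
  - Heating gives 2,6-dihydroxy-3,5-diprenyl-4-(triisopropylsilyloxy)benzophenone F7.
  - Methylation as in step 5 gives 2-hydroxy-6-methoxy-3,5-diprenyl-4-(triisopropylsilyloxy)benzophenone F8.
  - Bu4NF buffered with AcOH in THF at 0 °C releases 15.

**Step 6.**
- What may go wrong: acid-promoted closure of a prenyl group onto a neighbouring hydroxyl, or addition of HCl or methanol across the alkenes, may compete with acetal cleavage.
- Fallback (sets out from 6, returns at 15): the acid step is moved to a stage where no prenyl group exists.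
  - HCl in MeOH on 6 gives 4-hydroxy-2,6-bis(2-methylbut-3-yn-2-yloxy)benzophenone F9.
  - Silylation with chlorotriisopropylsilane and imidazole gives 2,6-bis(2-methylbut-3-yn-2-yloxy)-4-(triisopropylsilyloxy)benzophenone F5.
  - Semihydrogenation, rearrangement and methylation then give 2,6-bis(2-methylbut-3-en-2-yloxy)-4-(triisopropylsilyloxy)benzophenone F6, 2,6-dihydroxy-3,5-diprenyl-4-(triisopropylsilyloxy)benzophenone F7 and 2-hydroxy-6-methoxy-3,5-diprenyl-4-(triisopropylsilyloxy)benzophenone F8.
  - Buffered Bu4NF gives 15 without any acid in the presence of prenyl groups.

## Further compounds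

F0 | step 4 | none | none  
F1 | step 2 | 2-hydroxy-4-(methoxymethoxy)-6-(2-methylbut-3-en-2-yloxy)benzophenone | C=CC(C)(C)Oc1cc(OCOC)cc(O)c1C(=O)c1ccccc1  
F2 | step 2 | 2,6-dihydroxy-4-(methoxymethoxy)-3-prenylbenzophenone | COCOc1cc(O)c(C(=O)c2ccccc2)c(O)c1CC=C(C)C  
F3 | step 2 | 2-hydroxy-4-(methoxymethoxy)-6-(2-methylbut-3-yn-2-yloxy)-3-prenylbenzophenone | C#CC(C)(C)Oc1cc(OCOC)c(CC=C(C)C)c(O)c1C(=O)c1ccccc1  
F4 | step 1 | 2,6-dihydroxy-4-(triisopropylsilyloxy)benzophenone | CC(C)[Si](Oc1cc(O)c(C(=O)c2ccccc2)c(O)c1)(C(C)C)C(C)C  
F5 | step 1 | 2,6-bis(2-methylbut-3-yn-2-yloxy)-4-(triisopropylsilyloxy)benzophenone | C#CC(C)(C)Oc1cc(O[Si](C(C)C)(C(C)C)C(C)C)cc(OC(C)(C)C#C)c1C(=O)c1ccccc1  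
F6 | step 1 | 2,6-bis(2-methylbut-3-en-2-yloxy)-4-(triisopropylsilyloxy)benzophenone | C=CC(C)(C)Oc1cc(O[Si](C(C)C)(C(C)C)C(C)C)cc(OC(C)(C)C=C)c1C(=O)c1ccccc1  
F7 | step 1 | 2,6-dihydroxy-3,5-diprenyl-4-(triisopropylsilyloxy)benzophenone | CC(C)=CCc1c(O)c(C(=O)c2ccccc2)c(O)c(CC=C(C)C)c1O[Si](C(C)C)(C(C)C)C(C)C  
F8 | step 1 | 2-hydroxy-6-methoxy-3,5-diprenyl-4-(triisopropylsilyloxy)benzophenone | COc1c(C(=O)c2ccccc2)c(O)c(CC=C(C)C)c(O[Si](C(C)C)(C(C)C)C(C)C)c1CC=C(C)C  
F9 | step 6 | 4-hydroxy-2,6-bis(2-methylbut-3-yn-2-yloxy)benzophenone | C#CC(C)(C)Oc1cc(O)cc(OC(C)(C)C#C)c1C(=O)c1ccccc1  
A1 | alternative 1 | 3-methoxy-2,6-diprenyl-5-(triisopropylsiloxy)phenol | COc1cc(O[Si](C(C)C)(C(C)C)C(C)C)c(CC=C(C)C)c(O)c1CC=C(C)C  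
A2 | alternative 1 | 3-methoxy-4-prenylcyclobut-2-en-1-one (racemic) | COC1=CC(=O)C1CC=C(C)C  
A3 | alternative 1 | triisopropyl[(5-methylhex-4-en-1-yn-1-yl)oxy]silane | CC(C)=CCC#CO[Si](C(C)C)(C(C)C)C(C)C  
A4 | alternative 2 | 2,4,6-trihydroxy-3,5-diprenylbenzophenone | O=C(c1ccccc1)c1c(O)c(CC=C(C)C)c(O)c(CC=C(C)C)c1O  
A5 | alternative 2 | methyl 3,5,7-trioxo-7-phenyl-2,4-diprenylheptanoate (mixture of stereoisomers and tautomers) | COC(=O)C(CC=C(C)C)C(=O)C(CC=C(C)C)C(=O)CC(=O)c1ccccc1  
A6 | alternative 3 | methyl 2,4-dihydroxy-6-methoxy-3,5-diprenylbenzoate | COC(=O)c1c(OC)c(CC=C(C)C)c(O)c(CC=C(C)C)c1O  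
A7 | alternative 3 | 2,10-dimethylundeca-2,9-dien-6-one | CC(C)=CCCC(=O)CCC=C(C)C  
A8 | alternative 3 | dimethyl 2-(dimethoxymethylene)propanedioate | COC(OC)=C(C(=O)OC)C(=O)OC  
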